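**Retrosynthetic overview**
- The strategy rests on the six-membered ring C3a–C4–C5–C6–C7–C7a of the benzofuran-2,6-dione. It carries oxygen on C5, C6 and C7a and an exocyclic C3a=C3 alkene whose carbon C3 holds the aryl group and the C2 carbonyl, which is the pattern an (allenylvinyl)ketene derived from a squarate ester gives on ring closure.
- Last bond made: the O1–C2 lactone bond, by acid treatment of the fully substituted ortho-quinone methide methyl ester 19 (loss of two tert-butyl groups and methanol).
- Key disconnection: the C7a–C3a bond, which leads back to 4-allenylcyclobutenone 17 (thermal 4π opening, then 6π closure).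
- The allene of 17 comes from SN2' arylation of propargylic carbonate 15 with phenylboronic acid. Compound 15 comes from cyclobutenedione 5 (di-tert-butyl squarate and phenyllithium) and alkyne 12 (aryl Grignard and dimethyl oxalate, then ethynyl Grignard and chloroformate).
- Ring order: the four-membered ring is bought and kept until step 6, where it is exchanged for the six-membered carbocycle; the butenolide closes last, in step 7.

Key step: step 6

Remark on the chemistry: 12, 15 and 17 are carried as stereoisomer mixtures and the C3=C3a geometry of 19 is left open, because every stereogenic element before 21 is erased in steps 6 and 7. Di-tert-butyl squarate is taken as a purchasable reagent.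

**Step 1**
Reactants: 1 di-tert-butyl squarate (3,4-di-tert-butoxycyclobut-3-ene-1,2-dione); 2 phenyllithium
Product: 5 3-tert-butoxy-4-phenylcyclobut-3-ene-1,2-dione, via lithium alkoxide adduct 3 (not isolated), via trifluoroacetate ester 4 (not isolated)
Conditions: THF, −78 °C; then (CF3CO)2O, −78 °C; aq. NaHCO3
Reagents that add atoms: none
Why: Aryllithium 1,2-addition to one squarate carbonyl followed by trifluoroacetylation of the alkoxide should trigger ionisation to an alkoxy-stabilised cyclobutenyl cation, which sheds a tert-butyl cation (as isobutene) to unveil the second carbonyl; this is the standard squarate addition–rearrangement route to 3-alkoxy-4-arylcyclobutenediones.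

**Step 2**
Reactants: 6 1-bromo-4-tert-butoxybenzene; 7 dimethyl oxalate
Product: 9 methyl 2-(4-tert-butoxyphenyl)-2-oxoacetate, via arylmagnesium bromide 8 (not isolated)
Conditions: Mg, THF, 25–40 °C; then added to excess 7, THF, −78 °C; then H2O
Reagents that add atoms: none
Why: Grignard formation and inverse addition to excess oxalate diester at low temperature should stop at monoacylation because the tetrahedral magnesium hemiketal persists until work-up (Grignard acylation of an oxalate), and the aryl tert-butyl ether is inert to these conditions.

**Step 3**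
Reactants: 9 methyl 2-(4-tert-butoxyphenyl)-2-oxoacetate; 10 ethynylmagnesium bromide
Product: 12 methyl 2-(4-tert-butoxyphenyl)-2-(methoxycarbonyloxy)but-3-ynoate (racemic), via bromomagnesium alkoxide 11 (not isolated)
Conditions: THF, −78 → −20 °C; then ClCO2Me, −20 °C → rt
Reagents that add atoms: methyl chloroformate, COC(=O)Cl
Why: The ketone of an α-keto ester is much more electrophilic than the ester, so the alkynyl Grignard should add there only and the tertiary magnesium alkoxide is acylated in the same flask (Grignard 1,2-addition, then O-acylation); the propargylic stereocentre forms as a racemate and is not needed later.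

**Step 4**
Reactants: 12 methyl 2-(4-tert-butoxyphenyl)-2-(methoxycarbonyloxy)but-3-ynoate; 5 3-tert-butoxy-4-phenylcyclobut-3-ene-1,2-dione
Product: 15 methyl 2-(4-tert-butoxyphenyl)-4-(2-tert-butoxy-1-methoxy-4-oxo-3-phenylcyclobut-2-en-1-yl)-2-(methoxycarbonyloxy)but-3-ynoate (diastereomer mixture), via lithium acetylide 13 (not isolated), via lithium alkoxide adduct 14 (not isolated)
Conditions: LiN(SiMe3)2, THF, −78 °C; then 5, −78 °C; then MeOTf, −78 → 0 °C
Reagents that add atoms: methyl trifluoromethanesulfonate, COS(=O)(=O)C(F)(F)F
Why: LiN(SiMe3)2 should deprotonate the terminal alkyne without attacking the ester or carbonate, the lithium acetylide should add to the ketone-like carbonyl of 5 (the one beside the tert-butoxy-bearing carbon, the other being deactivated as a vinylogous ester), and MeOTf methylates the tertiary alkoxide (acetylide 1,2-addition to a cyclobutenedione with in situ O-alkylation); the new ring stereocentre forms without control and is erased in step 6.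

**Step 5**
Reactants: 15 the 4-alkynylcyclobutenone propargylic carbonate; 16 phenylboronic acid
Product: 17 methyl 2-(4-tert-butoxyphenyl)-4-(2-tert-butoxy-1-methoxy-4-oxo-3-phenylcyclobut-2-en-1-yl)-4-phenylbuta-2,3-dienoate (stereoisomer mixture)
Conditions: Pd(PPh3)4 (5 mol %), THF, 25–40 °C
Reagents that add atoms: none
Why: Zerovalent palladium should ionise the tertiary propargylic carbonate in anti-SN2' fashion with loss of CO2 to an allenylpalladium methoxide (divalent palladium), which transmetalates with the boronic acid without added base and reductively eliminates the tetrasubstituted allenoate (palladium-catalysed SN2' coupling of a propargylic carbonate with a boronic acid); the allene axis forms without control and the mild temperature should keep the cyclobutenone closed.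

**Step 6**
Reactants: 17 the 4-allenylcyclobutenone
Product: 19 methyl 2-(4-tert-butoxy-3-methoxy-6-oxo-2,5-diphenylcyclohexa-2,4-dien-1-ylidene)-2-(4-tert-butoxyphenyl)acetate (exocyclic alkene geometry not defined), via (Z)-dienylketene 18 (not isolated)
Conditions: toluene, 110 °C, argon
Reagents that add atoms: none
Why: Heating should open the C1–C4 bond of the cyclobutenone in a conrotatory 4π process to the (Z)-dienylketene 18, whose ketene carbon (future C7a) then bonds to the central allene carbon (future C3a) in a thermally allowed disrotatory 6π electrocyclization, so that the six-membered carbocycle appears with C7a as a ketone, the distal allene bond as the exocyclic C3a=C3 alkene and all six ring substituents in place. The closest known reaction type is the thermal ring expansion of 4-allenyl-4-alkoxycyclobutenones to ortho-quinone methides, the allenyl branch of the Moore rearrangement, here asked to accept a tetrasubstituted allenoate. The only ring closed is the carbocycle, through the C7a–C3a bond, and this six-membered closure is the only concerted 6π option open to the ketene. No stereocentre is created: the ring stereocentre and the allene axis of 17 are destroyed, and the C3=C3a geometry need not be controlled because step 7 can equilibrate it. The selectivity required is inward rotation of the allenyl group during ring opening, which the strong outward preference of the C4 methoxy donor should secure. The product has no hydrogen on C3 or C3a with which to tautomerise to an arene and is stabilised by its donor (C5 and C6 alkoxy, aryl) and acceptor (ester) groups, so the oxidation level of the target is reached without a redox reagent.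

**Step 7**
Reactants: 19 the ortho-quinone methide ester
Product: 21 3-(4-hydroxyphenyl)-5-methoxy-4,7-diphenyl-1-benzofuran-2,6-dione, via dihydroxy ester 20 (not isolated)
Conditions: CF3CO2H, CH2Cl2, 0 °C → rt
Reagents that add atoms: none
Why: CF3CO2H should cleave the vinylogous tert-butyl ester and the aryl tert-butyl ether by loss of isobutene; the freed vinylogous acid places a hydroxyl on C7a, and because the O-protonated quinone methide is a benzylic cation that rotates freely about C3a–C3, the ester can reach that hydroxyl and close the butenolide by 5-exo-trig acyl substitution with loss of methanol (acid-mediated dealkylative lactonisation), while the C5 methyl enol ether should survive anhydrous acid.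

**Compound list**
1 | di-tert-butyl squarate (3,4-di-tert-butoxycyclobut-3-ene-1,2-dione) | CC(C)(C)OC1=C(OC(C)(C)C)C(=O)C1=O | starting material
2 | phenyllithium | [Li]c1ccccc1 | starting material
3 | lithium 2,3-di-tert-butoxy-4-oxo-1-phenylcyclobut-2-en-1-olate | [Li]OC1(c2ccccc2)C(OC(C)(C)C)=C(OC(C)(C)C)C1=O | intermediate
4 | 2,3-di-tert-butoxy-4-oxo-1-phenylcyclobut-2-en-1-yl trifluoroacetate | O=C(OC1(c2ccccc2)C(OC(C)(C)C)=C(OC(C)(C)C)C1=O)C(F)(F)F | intermediate
5 | 3-tert-butoxy-4-phenylcyclobut-3-ene-1,2-dione | CC(C)(C)OC1=C(c2ccccc2)C(=O)C1=O | intermediate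
6 | 1-bromo-4-tert-butoxybenzene | CC(C)(C)Oc1ccc(Br)cc1 | starting material
7 | dimethyl oxalate | COC(=O)C(=O)OC | starting material
8 | (4-tert-butoxyphenyl)magnesium bromide | CC(C)(C)Oc1ccc([Mg]Br)cc1 | intermediate
9 | methyl 2-(4-tert-butoxyphenyl)-2-oxoacetate | COC(=O)C(=O)c1ccc(OC(C)(C)C)cc1 | intermediate
10 | ethynylmagnesium bromide | C#C[Mg]Br | starting material
11 | bromomagnesium alkoxide of methyl 2-(4-tert-butoxyphenyl)-2-hydroxybut-3-ynoate | COC(=O)C(C#C)(O[Mg]Br)c1ccc(OC(C)(C)C)cc1 | intermediate
12 | methyl 2-(4-tert-butoxyphenyl)-2-(methoxycarbonyloxy)but-3-ynoate (racemic) | COC(=O)OC(C#C)(C(=O)OC)c1ccc(OC(C)(C)C)cc1 | intermediate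
13 | lithium acetylide of 12 | [Li]C#CC(OC(=O)OC)(C(=O)OC)c1ccc(OC(C)(C)C)cc1 | intermediate
14 | lithium alkoxide from addition of 13 to 5 (alkynyl and OLi on ring C1, tert-butoxy on C2, phenyl on C3, ketone C4) | [Li]OC1(C#CC(OC(=O)OC)(C(=O)OC)c2ccc(OC(C)(C)C)cc2)C(OC(C)(C)C)=C(c2ccccc2)C1=O | intermediate
15 | methyl 2-(4-tert-butoxyphenyl)-4-(2-tert-butoxy-1-methoxy-4-oxo-3-phenylcyclobut-2-en-1-yl)-2-(methoxycarbonyloxy)but-3-ynoate (diastereomer mixture) | COC(=O)OC(C#CC1(OC)C(OC(C)(C)C)=C(c2ccccc2)C1=O)(C(=O)OC)c1ccc(OC(C)(C)C)cc1 | intermediate
16 | phenylboronic acid | OB(O)c1ccccc1 | starting material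
17 | methyl 2-(4-tert-butoxyphenyl)-4-(2-tert-butoxy-1-methoxy-4-oxo-3-phenylcyclobut-2-en-1-yl)-4-phenylbuta-2,3-dienoate (stereoisomer mixture) | COC(=O)C(=C=C(c1ccccc1)C1(OC)C(OC(C)(C)C)=C(c2ccccc2)C1=O)c1ccc(OC(C)(C)C)cc1 | intermediate
18 | methyl (5Z)-6-tert-butoxy-2-(4-tert-butoxyphenyl)-5-methoxy-8-oxo-4,7-diphenylocta-2,3,5,7-tetraenoate (dienylketene) | O=C=C(c1ccccc1)/C(OC(C)(C)C)=C(OC)\C(c1ccccc1)=C=C(c1ccc(OC(C)(C)C)cc1)C(=O)OC | intermediate
19 | methyl 2-(4-tert-butoxy-3-methoxy-6-oxo-2,5-diphenylcyclohexa-2,4-dien-1-ylidene)-2-(4-tert-butoxyphenyl)acetate (alkene geometry not defined) | COC(=O)C(c1ccc(OC(C)(C)C)cc1)=C1C(=O)C(c2ccccc2)=C(OC(C)(C)C)C(OC)=C1c1ccccc1 | intermediate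
20 | methyl 2-(4-hydroxy-3-methoxy-6-oxo-2,5-diphenylcyclohexa-2,4-dien-1-ylidene)-2-(4-hydroxyphenyl)acetate | COC(=O)C(c1ccc(O)cc1)=C1C(=O)C(c2ccccc2)=C(O)C(OC)=C1c1ccccc1 | intermediate
21 | 3-(4-hydroxyphenyl)-5-methoxy-4,7-diphenyl-1-benzofuran-2,6-dione (CNP0282683.0) | COC1=C(c2ccccc2)C2=C(c3ccc(O)cc3)C(=O)OC2=C(c2ccccc2)C1=O | target

**Step count**
Total steps: 7. Longest linear sequence: 6 steps (6 → 9 → 12 → 15 → 17 → 19 → 21).

**Steps most likely to fail**

Step 6. The ring-opened ketene may close only slowly on the fully substituted allene, so that it reverts or is diverted, or thermal loss of isobutene from the vinylogous ester may outrun the electrocyclization. The fallback sets out from 5 and 9 and comes back at 21, reaching the same oxidation level through an arene.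
- 1-Phenylethenyllithium (from α-bromostyrene and t-BuLi, THF, −78 °C) would be added to 5 at the same carbonyl as in step 4 and the alkoxide methylated with MeOTf, giving 3-tert-butoxy-4-methoxy-2-phenyl-4-(1-phenylethenyl)cyclobut-2-en-1-one F1.
- Heating F1 in toluene (classical Moore ring expansion of a 4-alkenylcyclobutenone, closure onto the CH2 terminus and tautomerisation) should give 3-tert-butoxy-4-methoxy-2,5-diphenylphenol F2. Its single free ring position is the future C3a, ortho to the hydroxyl and para to the tert-butoxy oxygen.
- F2 and keto ester 9 would then be combined with BF3·OEt2 in CH2Cl2. The Lewis acid should remove the three tert-butyl groups, the keto ester should hydroxyalkylate the free position (Friedel–Crafts) and the ortho-hydroxyl should lactonise with loss of methanol, giving 3,6-dihydroxy-3-(4-hydroxyphenyl)-5-methoxy-4,7-diphenyl-1-benzofuran-2(3H)-one F3.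
- Acid-promoted vinylogous dehydration of F3 (expulsion of the tertiary hydroxyl with help of the para-hydroxyl) should give 21 without any redox step.

Step 5. Oxidative addition may be slow at an alkyne terminus shielded by the quaternary ring carbon, so that protodeboronation or premature opening of the four-membered ring in the presence of palladium competes. The fallback sets out from 15 and comes back at 17 without a new compound. It uses stoichiometric anti-SN2' substitution by a phenylcopper reagent, PhCu·MgBr2, prepared from PhMgBr and CuBr·SMe2 (monovalent copper) in THF at −78 → −40 °C. This attacks the alkyne terminus directly with departure of the carbonate and needs no allenylpalladium species; at that temperature the organocopper should leave the ring carbonyl and the esters alone.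

Step 4. The lithium acetylide may expel its own propargylic carbonate (γ-elimination) or be consumed by the carbonate and ester carbonyls before it reaches the dione. The fallback sets out from 9 and comes back at 15, carrying the tertiary oxygen as a silyl ether through the acetylide stage.
- After addition of 10, the magnesium alkoxide would be trapped with Me3SiCl in place of the chloroformate, giving methyl 2-(4-tert-butoxyphenyl)-2-(trimethylsilyloxy)but-3-ynoate F4.
- LiN(SiMe3)2, then 5, then MeOTf as in step 4 should give methyl 2-(4-tert-butoxyphenyl)-4-(2-tert-butoxy-1-methoxy-4-oxo-3-phenylcyclobut-2-en-1-yl)-2-(trimethylsilyloxy)but-3-ynoate F5.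
- Bu4NF buffered with AcOH (THF, 0 °C) should free methyl 2-(4-tert-butoxyphenyl)-4-(2-tert-butoxy-1-methoxy-4-oxo-3-phenylcyclobut-2-en-1-yl)-2-hydroxybut-3-ynoate F6.
- Deprotonation of F6 with LiN(SiMe3)2 and acylation with ClCO2Me (THF, −78 °C) should deliver 15.

**Further compounds**
F1 | step 6 | 3-tert-butoxy-4-methoxy-2-phenyl-4-(1-phenylethenyl)cyclobut-2-en-1-one | COC1(C(=C)c2ccccc2)C(OC(C)(C)C)=C(c2ccccc2)C1=O
F2 | step 6 | 3-tert-butoxy-4-methoxy-2,5-diphenylphenol | COc1c(-c2ccccc2)cc(O)c(-c2ccccc2)c1OC(C)(C)C
F3 | step 6 | 3,6-dihydroxy-3-(4-hydroxyphenyl)-5-methoxy-4,7-diphenyl-1-benzofuran-2(3H)-one | COc1c(O)c(-c2ccccc2)c2OC(=O)C(O)(c3ccc(O)cc3)c2c1-c1ccccc1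
F0 | step 5 | none | none
F4 | step 4 | methyl 2-(4-tert-butoxyphenyl)-2-(trimethylsilyloxy)but-3-ynoate | COC(=O)C(C#C)(O[Si](C)(C)C)c1ccc(OC(C)(C)C)cc1
F5 | step 4 | methyl 2-(4-tert-butoxyphenyl)-4-(2-tert-butoxy-1-methoxy-4-oxo-3-phenylcyclobut-2-en-1-yl)-2-(trimethylsilyloxy)but-3-ynoate | COC(=O)C(C#CC1(OC)C(OC(C)(C)C)=C(c2ccccc2)C1=O)(O[Si](C)(C)C)c1ccc(OC(C)(C)C)cc1
F6 | step 4 | methyl 2-(4-tert-butoxyphenyl)-4-(2-tert-butoxy-1-methoxy-4-oxo-3-phenylcyclobut-2-en-1-yl)-2-hydroxybut-3-ynoate | COC(=O)C(O)(C#CC1(OC)C(OC(C)(C)C)=C(c2ccccc2)C1=O)c1ccc(OC(C)(C)C)cc1
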